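All runs are simulated with constants of no real substance; the scatter is artificial.

Late in the beta run, at 20.0 h, the left-handed substrate stood at 62.8% of its own charge and the right-handed substrate at 75.4%, readings with a scatter of 1 percentage point. On the list of suspects both substrates react with the same catalyst and the same coupling partner, each first order in itself. So ln([substrate]/charge) is, for each, one shared time integral times its own rate constant, and that integral cancels in the ratio of the two logarithms. I read this ratio as 1.65, the selectivity factor.

| setting | epsilon | gamma | beta | flask |
|---|---|---|---|---|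
| left-handed substrate | 0.020 M | 0.020 M | 0.020 M | 0.020 M |
| right-handed substrate | 0.020 M | 0.020 M | 0.020 M | 0.020 M |
| solid reagent | 0.027 M | 0.060 M | 0.040 M | 0.0400 M |
| precatalyst | 0.19 mM | 0.19 mM | 0.38 mM | 0.19 mM |
| added ligand | 0.56 mM | 0.56 mM | 0.56 mM | 0.56 mM |
| remark | run made earlier | run made earlier | run made earlier |  |
| time |  |  |  | 15 h |

- epsilon (time / h: right-handed substrate / %, left-handed substrate / %, left-handed product / %): 1.00: 50.3, 49.3, 0.3; 3.00: 50.9, 49.4, 2.8; 5.00: 49.0, 46.8, 3.9; 8.00: 47.5, 45.5, 4.9; 10.0: 46.7, 45.8, 6.9; 15.0: 46.2, 43.5, 6.8; 20.0: 44.7, 41.1, 7.2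
- gamma (time / h: right-handed substrate / %, left-handed substrate / %, left-handed product / %): 1.33: 49.5, 50.1, 0.9; 2.00: 50.3, 49.1, 0; 3.00: 49.8, 48.1, 0; 5.00: 50.5, 44.7, 4.0; 8.00: 46.4, 45.3, 6.3; 12.0: 46.2, 44.0, 7.1; 20.0: 46.2, 40.4, 8.6
- beta (time / h: right-handed substrate / %, left-handed substrate / %, left-handed product / %): 4.00: 47.3, 45.1, 3.5; 8.00: 42.6, 41.3, 9.5; 10.0: 43.1, 37.0, 10.2; 15.0: 40.0, 34.7, 14.0; 20.0: 37.7, 31.4, 18.7

(standard deviation of a reading: 1 percentage point)

- catalyst is single-handed; left-handed substrate and right-handed substrate are mirror images of each other, charged as a racemate, each of them at the stated concentration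
- as a solid, counted per litre of solution: solid reagent
- on the list of suspects stand: precatalyst -> catalyst; coupling partner + catalyst + right-handed substrate -> catalyst + right-handed product; solid reagent <-> coupling partner; catalyst + added ligand <-> idle complex; coupling partner + catalyst + left-handed substrate -> catalyst + left-handed product
- at the start none of the solid reagent is in solution

- whether the excess of right-handed substrate over left-handed substrate among what is left of the two reaches 99% by 15 h (no / yes)
- the highest excess of right-handed substrate over left-handed substrate among what is left of the two up to 15 h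

An excess of 99.0% needs [left-handed substrate]/[right-handed substrate] at (1 − excess)/(1 + excess). With the ratio of logarithms held at 1.65, the right-handed substrate then has to fall by 3.55 powers of ten, to 0.0282% of its charge. The beta run, with twice the precatalyst of the flask, had lost 0.123 of a power of ten of its right-handed substrate by 20.0 h, far short of that, and the flask stops earlier. So I said no for the flask.

The forecast also said no and put the top at 4%, between 2.5% and 5.5%, “rising steadily with time, so the maximum falls at 15 h”. That top is its figure, not one I reckoned.

The flask gave no, with a top of 2.91%.

    precatalyst → catalyst (k = 1.40 × 10⁻⁴ /s)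
    coupling partner + catalyst + right-handed substrate → catalyst + right-handed product (k = 4.70 /M²/s)
    solid reagent ⇌ coupling partner, rate k3*(cs3 - [coupling partner]) while solid is left; crystals form when [coupling partner] > cs3 (solubility = 17.0 mM, k = 7.70 × 10⁻⁵ /s)
    catalyst + added ligand ⇌ idle complex (K = 30000 /M, k = 0.270 /M/s)
    coupling partner + catalyst + left-handed substrate → catalyst + left-handed product (k = 7.50 /M²/s)

At 15.0 h the flask held 91% of its right-handed substrate, and raising that to the power 1.65 gives an excess of 3.16%. The forecast would have been wrong for the neighbour charged with 7.6 × 10⁻⁴ M of precatalyst. There 53% of the right-handed substrate remained, the same power gives 20.3%, and the top stood above the forecast's range, at 18.7%.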